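(The numbers of this flask were chosen freely; the flask was simulated.)

Slowness of the partner feed is the question for the next run: partner charged at once, dosed over 8.00 min, or passed through a tank.

| setting | beta | theta | epsilon | alpha |
|---|---|---|---|---|
| substrate | 23 mM | 23 mM | 23 mM | 23 mM |
| partner | 34.5 mM (fed, over 8.00 min) | 34.5 mM | 34.5 mM | 34.5 mM |
| time | 10 min | 10 min |  |  |
| remark | a stirred flask in which partner is dosed at a steady rate over 8.00 min without added volume, worked up at 10 min | a closed flask charged with all of it at once and left for 10 min | a single well-mixed tank run continuously and read at steady state, 10 min in it on average | one stirred flow tank at steady state, fed with the mixture as stated, mean residence time 100 min |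

    intermediate B → side product A (k1 = 0.0051 s⁻¹)
    intermediate B → side product B (k2 = 9.4 × 10⁻⁴ s⁻¹)
    intermediate A → target (k3 = 0.0092 s⁻¹)
    partner + intermediate A → intermediate B (k4 = 0.098 M⁻¹ s⁻¹)
    substrate ⇌ intermediate A (K5 = 13, k5 = 0.024 s⁻¹)
    substrate + target ⇌ idle adduct, settled at all times (K6 = 94 M⁻¹)

- in percentages every species weighs as the substrate in it: one idle adduct counts as two
- for target the idle adduct is counted in
- the stated concentrations are those of everything mixed, before any reaction; amounts are the same in each set-up
- the feed brings no volume worth counting
- in an amount of target, one idle adduct counts as one target
- run time (beta): 10 min

- the set-up with the highest amount of target at the outlet or at the end, in percent of the substrate put in ("none" if the first two lie within 2 percentage points) (beta / theta / epsilon / alpha / none)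
- amount of target at the outlet or at the end, in percent of the substrate put in, beta
- amount of target at the outlet or at the end, in percent of the substrate put in, theta
- amount of target at the outlet or at the end, in percent of the substrate put in, epsilon
- amount of target at the outlet or at the end, in percent of the substrate put in, alpha

1. Besides falling back to substrate, intermediate A has two ways forward: it goes to target with rate constant 0.0092 s⁻¹, or it meets partner and goes to intermediate B with rate constant 0.098 M⁻¹ s⁻¹. The symmetric case serves as the zero of the scale. The first constant over the second is 93.9 mM, the even-split partner concentration, c(even), at which the two branches run equally.

2. Of the intermediate A that goes forward, the share that becomes target, the selectivity, is c(even)/(c(even) + c(partner)). In theta, c(partner) starts at 34.5 mM, so the share starts at 73.1 %.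

3. In beta, the mean life of intermediate A on the target branch, the inverse of its rate constant, is 1.81 min, which is shorter than the dosing. In beta, c(partner) rises steadily from zero and the feed delivers 7.81 mM in that time, so this estimate takes that as the mean level met by intermediate A, and the share is about 92.3 %. The delay from the idle adduct is not reckoned here.

4. The tanks receive the whole mixture together, so this reckoning places their share beside that of theta and leaves their conversion open. The next run therefore doses partner and keeps the charge unchanged.

5. The forecast names beta, with 87.5 % for beta, 72 % for theta, 57 % for epsilon and 73.5 % for alpha. Its ground is that “dosing partner keeps it low while most of the substrate converts”. Its beta lies below the share reckoned above.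

6. The simulation gives beta as best, with 88.8 % for beta, 74.0 % for theta, 57.2 % for epsilon and 73.7 % for alpha.

The forecast holds, and dosing stays in the next run. In beta, the slow dosing of partner carries 15 percentage points: charged at once, the flask gives 74.0 % instead of 88.8 %. Read as a share of the whole charge, the 90.1 % that beta reaches by 100 min corresponds to a mean partner level of 10.3 mM, which is higher than the 7.81 mM reckoned. The alpha tank reads 29.2 mM of partner, where the even-split rule gives a share of 76.3 % of the intermediate A going forward, and alpha delivers 73.7 % of the substrate put in.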